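**Plan**

Route labels (used in the plan and in the Why lines; compound names keep IUPAC locants): C1 oxygen-bearing bridgehead, C2 CMe2, C3 CH(prenyl), C4 CH2, C5 prenylated bridgehead, C6 lactone C=O, O7 lactone oxygen, C8 bridging ketone, C9 side-chain ketone, C10 sec-butyl CH.
Retrosynthesis: both prenyl termini are cut back to allyl groups, then C3–allyl and C4–C5 are cut, which opens the carbocycle (C1, C2, C3, C4, C5, C8) to a 5,5-disubstituted tetronic acid; C5–allyl is removed; O7–C1 and C1–C2 are then cut together to an acyclic diazo diketone prenyl ester, made from prenyl acetoacetate and (R)-2-methylbutanoic acid.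
Enabling feature: C1 carries O7, the two carbonyl carbons C8 and C9 and the fully substituted C2. This is the pattern left when a carbenoid flanked by two ketones takes the alkoxy oxygen of a prenyl ester into the five-membered lactone ring (C1, O7, C6, C5, C8) and receives the prenyl group at its dimethyl terminus.
Forward: chain assembly and diazo transfer; lactone ring by ylide formation and [2,3]-shift; allylation and bromination at C5; carbocycle by 6-endo bromine-transfer radical cyclisation (C4–C5); radical allylation at C3; double cross-metathesis to the two prenyl groups.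
Stereochemistry: C10 comes with (R)-2-methylbutanoic acid; C1 is set by the chiral dirhodium catalyst in the rearrangement; C5 follows from C1 because the three-carbon bridge can only close cis across the lactone; C3 is set by allyl delivery to the radical on the face anti to the lactone bridge.

Key step: step 5

Assumption: which antipode of the dirhodium catalyst gives the required C1 configuration cannot be predicted; Rh2(PTTL)4 is defined as the one that favours 10 over its C1 epimer.

**Route**

Step 1
Reactants: 1 2,2,6-trimethyl-4H-1,3-dioxin-4-one; 2 3-methylbut-2-en-1-ol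
Product: 3 3-methylbut-2-en-1-yl 3-oxobutanoate (prenyl acetoacetate)
Conditions: toluene, 110 °C, acetone distilled off
Reagents that add atoms: none
Why: Thermal retro-[4+2] fragmentation of the dioxinone releases acetylketene, which the primary alcohol traps (acylketene acetoacetylation) under neutral conditions that leave the trisubstituted alkene alone.

Step 2
Reactants: 4 (2R)-2-methylbutanoic acid
Product: 6 (2R)-N-methoxy-N,2-dimethylbutanamide, via acyl imidazolide 5 (not isolated)
Conditions: CDI, CH2Cl2, 0 °C → rt; then MeNH(OMe)·HCl, rt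
Reagents that add atoms: N,O-dimethylhydroxylamine hydrochloride, CNOC.Cl; 1,1'-carbonyldiimidazole, O=C(n1ccnc1)n1ccnc1 (imidazolyl group of intermediate 5 only)
Why: Weinreb amide formation through the acyl imidazolide needs no base stronger than imidazole, so the α-stereocentre should be carried through unchanged.

Step 3
Reactants: 3 3-methylbut-2-en-1-yl 3-oxobutanoate; 6 (2R)-N-methoxy-N,2-dimethylbutanamide
Product: 7 3-methylbut-2-en-1-yl (6R)-6-methyl-3,5-dioxooctanoate
Conditions: 3 (1.5 equiv), NaH, THF, 0 °C; n-BuLi, 0 °C; then 6, −78 → 0 °C; 1 M aq. HCl, 0 °C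
Reagents that add atoms: none
Why: γ-Acylation of the acetoacetate dianion with a Weinreb amide: the terminal carbanion adds to the amide and the chelated tetrahedral adduct survives until the acidic quench, so over-addition and enolisation next to the sec-butyl centre should be avoided.

Step 4
Reactants: 7 3-methylbut-2-en-1-yl (6R)-6-methyl-3,5-dioxooctanoate
Product: 8 3-methylbut-2-en-1-yl (6R)-4-diazo-6-methyl-3,5-dioxooctanoate
Conditions: p-ABSA (1.0 equiv), Et3N, MeCN, 0 °C → rt
Reagents that add atoms: 4-acetamidobenzenesulfonyl azide (p-ABSA), CC(=O)Nc1ccc(cc1)S(=O)(=O)N=[N+]=[N-]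
Why: Regitz diazo transfer: Et3N removes the most acidic proton, that of the methylene between the two ketones, and a single equivalent of sulfonyl azide delivers N2 there, leaving the less acidic β-keto ester methylene (C5) and the sec-butyl centre untouched.

Step 5
Reactants: 8 3-methylbut-2-en-1-yl (6R)-4-diazo-6-methyl-3,5-dioxooctanoate
Product: 10 (5R)-5-[(2R)-2-methylbutanoyl]-5-(2-methylbut-3-en-2-yl)furan-2,4(3H,5H)-dione, via oxonium ylide 9 (not isolated)
Conditions: Rh2(PTTL)4 (2 mol%, antipode giving the (5R) product; PTTL = N-phthaloyl-tert-leucinate), CH2Cl2, 0 °C → rt, slow addition of 8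
Reagents that add atoms: none
Why: Proposed new method: Rh2(PTTL)4, a tetracarboxylate of divalent rhodium, should expel N2 from 8 to leave an electrophilic carbenoid at C1 between the C8 and C9 ketones; the alkoxy oxygen of the prenyl ester adds to it to give the rhodium-associated oxonium ylide 9, and the prenyl group then moves from O7 to C1 through a five-membered envelope transition state with allylic transposition, which forms O7–C1 and C1–C2 and releases the neutral lactone. The closest known reaction type is the rhodium- or copper-catalysed formation and [2,3]-sigmatropic rearrangement of oxonium ylides from diazo ketones that carry allyl ethers, which gives 2-allyltetrahydrofuran-3-ones; new here is an ester alkoxy oxygen, a weaker donor, as the ylide-forming atom. The lactone ring (C1, O7, C6, C5, C8) closes by 5-exo-trig attack of O7 on the metal-bound carbenoid carbon. C1 is the only stereocentre formed and is controlled by the chiral carboxylate ligands, which stay on the ylide during the shift; the distant C10 centre gives little bias, and a C1 epimer would be a diastereomer that can be removed. The step needs chemoselectivity for the alkoxy-oxygen ylide over the carbonyl-oxygen ylide, cyclopropanation, Wolff rearrangement and a [1,2]-shift: the carbonyl ylide has no sigmatropic exit and should revert at the metal, C5 is still CH2 so that no alkene lies within reach of C1, and the concerted five-centre path is favoured over radical-pair migration for a prenyl group. The acyl-oxonium character of 9 weakens the O7–CH2 bond, so the shift should be fast once the ylide exists.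

Step 6
Reactants: 10 (5R)-5-[(2R)-2-methylbutanoyl]-5-(2-methylbut-3-en-2-yl)furan-2,4(3H,5H)-dione
Product: 11 (5R)-4-hydroxy-5-[(2R)-2-methylbutanoyl]-5-(2-methylbut-3-en-2-yl)-3-(prop-2-en-1-yl)furan-2(5H)-one
Conditions: allyl methyl carbonate (1.0 equiv), Pd(PPh3)4 (5 mol%), THF, rt
Reagents that add atoms: allyl methyl carbonate, C=CCOC(=O)OC
Why: Tsuji–Trost allylation under neutral conditions: zerovalent palladium ionises the carbonate to a π-allyl complex and methoxide, the tetronate attacks through C5 because O-allyl isomers re-ionise, and a single equivalent of carbonate together with the lower acidity and greater crowding of the C-allylated enol should hold the reaction at mono-allylation.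

Step 7
Reactants: 11 (5R)-4-hydroxy-5-[(2R)-2-methylbutanoyl]-5-(2-methylbut-3-en-2-yl)-3-(prop-2-en-1-yl)furan-2(5H)-one
Product: 12 (5S)-3-bromo-5-[(2R)-2-methylbutanoyl]-5-(2-methylbut-3-en-2-yl)-3-(prop-2-en-1-yl)furan-2,4(3H,5H)-dione (both epimers at the brominated carbon)
Conditions: NBS (1.05 equiv), CH2Cl2, 0 °C, dark
Reagents that add atoms: N-bromosuccinimide, O=C1CCC(=O)N1Br
Why: Electrophilic α-bromination of the fully enolised 2-substituted 1,3-dicarbonyl unit is far faster than attack of NBS on monosubstituted alkenes; C5 becomes a stereocentre formed as both epimers, which does not matter because it is turned into a planar radical in the next step.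

Step 8
Reactants: 12 (5S)-3-bromo-5-[(2R)-2-methylbutanoyl]-5-(2-methylbut-3-en-2-yl)-3-(prop-2-en-1-yl)furan-2,4(3H,5H)-dione
Product: 13 (1S,3S,5S)-3-bromo-4,4-dimethyl-5-[(2R)-2-methylbutanoyl]-1-(prop-2-en-1-yl)-6-oxabicyclo[3.2.1]octane-7,8-dione
Conditions: Et3B (0.3 equiv), air, CH2Cl2 (0.05 M), rt
Reagents that add atoms: none
Why: Bromine atom-transfer radical cyclisation (Kharasch-type chain): the electrophilic C5 radical adds to the terminal vinyl carbon C4 in the 6-endo mode, favoured when the ketone lies inside the forming ring and the internal alkene carbon is neopentyl, and the C3 radical takes bromine from a second molecule of 12; the new C5 centre can only form cis-bridged to C1, and bromine is expected on the face anti to the lactone bridge (either C3 epimer serves in step 9).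

Step 9
Reactants: 13 (1S,3S,5S)-3-bromo-4,4-dimethyl-5-[(2R)-2-methylbutanoyl]-1-(prop-2-en-1-yl)-6-oxabicyclo[3.2.1]octane-7,8-dione
Product: 14 (1S,3S,5S)-4,4-dimethyl-5-[(2R)-2-methylbutanoyl]-1,3-di(prop-2-en-1-yl)-6-oxabicyclo[3.2.1]octane-7,8-dione
Conditions: CH2=CHCH2SnBu3 (3 equiv), AIBN (0.2 equiv), PhH, 80 °C
Reagents that add atoms: allyltributylstannane, C=CC[Sn](CCCC)(CCCC)CCCC
Why: Keck radical allylation: Bu3Sn• abstracts bromine and the C3 radical adds to the stannane with loss of Bu3Sn•; the face syn to the O7–C6 bridge is screened because that bridge is syn-axial to C3 in the chair, so the allyl group should enter anti to the lactone bridge and end equatorial with H toward the lactone, as in the target.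

Step 10
Reactants: 14 (1S,3S,5S)-4,4-dimethyl-5-[(2R)-2-methylbutanoyl]-1,3-di(prop-2-en-1-yl)-6-oxabicyclo[3.2.1]octane-7,8-dione
Product: 15 (1S,3S,5S)-4,4-dimethyl-1,3-bis(3-methylbut-2-en-1-yl)-5-[(2R)-2-methylbutanoyl]-6-oxabicyclo[3.2.1]octane-7,8-dione
Conditions: second-generation Grubbs catalyst RuCl2(=CHPh)(PCy3)(H2IMes) (10 mol%), 2-methylbut-2-ene/CH2Cl2, 40 °C, sealed tube
Reagents that add atoms: 2-methylbut-2-ene, CC=C(C)C
Why: Olefin cross-metathesis of the two monosubstituted allyl groups with a large excess of 2-methylbut-2-ene exchanges each =CH2 terminus for =CMe2, the trisubstituted prenyl products being too hindered to re-enter the cycle, and no stereocentre is touched.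

**Compound list**

1 | 2,2,6-trimethyl-4H-1,3-dioxin-4-one | CC1=CC(=O)OC(C)(C)O1 | starting material
2 | 3-methylbut-2-en-1-ol (prenol) | CC(C)=CCO | starting material
3 | 3-methylbut-2-en-1-yl 3-oxobutanoate | CC(=O)CC(=O)OCC=C(C)C | intermediate
4 | (2R)-2-methylbutanoic acid | CC[C@@H](C)C(=O)O | starting material
5 | 1-[(2R)-2-methylbutanoyl]-1H-imidazole (acyl imidazolide, not isolated) | CC[C@@H](C)C(=O)n1ccnc1 | intermediate
6 | (2R)-N-methoxy-N,2-dimethylbutanamide | CC[C@@H](C)C(=O)N(C)OC | intermediate
7 | 3-methylbut-2-en-1-yl (6R)-6-methyl-3,5-dioxooctanoate | CC[C@@H](C)C(=O)CC(=O)CC(=O)OCC=C(C)C | intermediate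
8 | 3-methylbut-2-en-1-yl (6R)-4-diazo-6-methyl-3,5-dioxooctanoate | CC[C@@H](C)C(=O)C(=[N+]=[N-])C(=O)CC(=O)OCC=C(C)C | intermediate
9 | 2-[(2R)-2-methylbutanoyl]-1-(3-methylbut-2-en-1-yl)-3,5-dioxooxolan-1-ium-2-ide (oxonium ylide, drawn free of rhodium, not isolated) | CC[C@@H](C)C(=O)[C-]1C(=O)CC(=O)[O+]1CC=C(C)C | intermediate
10 | (5R)-5-[(2R)-2-methylbutanoyl]-5-(2-methylbut-3-en-2-yl)furan-2,4(3H,5H)-dione (tetronic acid, drawn as the diketo tautomer) | CC[C@@H](C)C(=O)[C@]1(C(C)(C)C=C)OC(=O)CC1=O | intermediate
11 | (5R)-4-hydroxy-5-[(2R)-2-methylbutanoyl]-5-(2-methylbut-3-en-2-yl)-3-(prop-2-en-1-yl)furan-2(5H)-one (enol tautomer) | CC[C@@H](C)C(=O)[C@]1(C(C)(C)C=C)OC(=O)C(CC=C)=C1O | intermediate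
12 | (5S)-3-bromo-5-[(2R)-2-methylbutanoyl]-5-(2-methylbut-3-en-2-yl)-3-(prop-2-en-1-yl)furan-2,4(3H,5H)-dione (both epimers at ring C3, route label C5; same geometry at ring C5 as in 11, the descriptor changes by priority only) | CC[C@@H](C)C(=O)[C@]1(C(C)(C)C=C)OC(=O)C(Br)(CC=C)C1=O | intermediate
13 | (1S,3S,5S)-3-bromo-4,4-dimethyl-5-[(2R)-2-methylbutanoyl]-1-(prop-2-en-1-yl)-6-oxabicyclo[3.2.1]octane-7,8-dione (bromine anti to the lactone bridge) | CC[C@@H](C)C(=O)[C@@]12OC(=O)[C@@](CC=C)(C[C@H](Br)C1(C)C)C2=O | intermediate
14 | (1S,3S,5S)-4,4-dimethyl-5-[(2R)-2-methylbutanoyl]-1,3-di(prop-2-en-1-yl)-6-oxabicyclo[3.2.1]octane-7,8-dione | CC[C@@H](C)C(=O)[C@@]12OC(=O)[C@@](CC=C)(C[C@H](CC=C)C1(C)C)C2=O | intermediate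
15 | (1S,3S,5S)-4,4-dimethyl-1,3-bis(3-methylbut-2-en-1-yl)-5-[(2R)-2-methylbutanoyl]-6-oxabicyclo[3.2.1]octane-7,8-dione | CC[C@@H](C)C(=O)[C@@]12OC(=O)[C@@](CC=C(C)C)(C[C@H](CC=C(C)C)C1(C)C)C2=O | target

Total step count: 10
Longest linear sequence: 9 steps (4 → 15 through steps 2 to 10; equally 1 → 15 through steps 1 and 3 to 10)

**Steps most likely to fail**

1. Step 5 (proposed new method).
What may go wrong: the carbenoid may be captured by the ester carbonyl oxygen and then quenched by proton transfer from C5. The acyl-oxonium ylide may also ionise to a prenyl cation and an enolate that recombine without transposition. The catalyst may give little induction at C1.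
Fallback in known chemistry, setting out from 8 and returning at 10: slow addition of 8 to Rh2(OAc)4 (1 mol%) in CH2Cl2 containing an excess of 2 at room temperature should give, by intermolecular O–H insertion, 3-methylbut-2-en-1-yl (6R)-6-methyl-4-[(3-methylbut-2-en-1-yl)oxy]-3,5-dioxooctanoate F1. Its enolate, formed with DBU in CH2Cl2 at 0 °C, should undergo [2,3]-Wittig rearrangement to the tertiary alcohol 3-methylbut-2-en-1-yl (6R)-4-hydroxy-6-methyl-4-(2-methylbut-3-en-2-yl)-3,5-dioxooctanoate F2 (both epimers at the carbinol carbon). F2 lactonises onto the prenyl ester with loss of prenol to give 10 together with its C1 epimer, (5S)-5-[(2R)-2-methylbutanoyl]-5-(2-methylbut-3-en-2-yl)furan-2,4(3H,5H)-dione F3, which is to be removed by chromatography.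

2. Step 8.
What may go wrong: the bromine-transfer chain may not propagate, because abstraction of bromine from the crowded tertiary bromide 12 by the neopentyl-type C3 radical may be slower than reduction, β-scission back to the open radical or loss of HBr from the product.
Fallback, setting out from 12 and returning at 14 without passing through 13 (no new compound, F0): 12 is heated with CH2=CHCH2SnBu3 (2 equiv, 0.05 M) and AIBN in benzene at 80 °C. Bu3Sn• then carries the chain, the C5 radical cyclises 6-endo and the C3 radical is trapped directly by the stannane (tin-mediated tandem cyclisation–allylation). The low stannane concentration is chosen so that ring closure outruns allylation at C5.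

3. Step 9.
What may go wrong: allyl transfer to the C3 radical may show poor facial selectivity, because the axial methyl group on C2 also hinders the face anti to the lactone bridge, and slow trapping may allow ring reopening.
Fallback under thermodynamic control, setting out from 13 and returning at 14: radical carbonylation of 13 (Bu3SnH added slowly, CO 80 atm, AIBN, benzene, 80 °C) should give the C3 aldehyde, which Et3N in CH2Cl2 equilibrates through its enol to the equatorial epimer (1S,3S,5S)-4,4-dimethyl-5-[(2R)-2-methylbutanoyl]-7,8-dioxo-1-(prop-2-en-1-yl)-6-oxabicyclo[3.2.1]octane-3-carbaldehyde F4. Wittig reaction with Ph3P=CHOMe (from MeOCH2PPh3Cl and KN(SiMe3)2, THF, −78 → 0 °C) gives the enol ether (1S,3R,5S)-3-(2-methoxyethenyl)-4,4-dimethyl-5-[(2R)-2-methylbutanoyl]-1-(prop-2-en-1-yl)-6-oxabicyclo[3.2.1]octane-7,8-dione F5. Dilute aqueous HCl in THF unmasks 2-[(1S,3R,5S)-4,4-dimethyl-5-[(2R)-2-methylbutanoyl]-7,8-dioxo-1-(prop-2-en-1-yl)-6-oxabicyclo[3.2.1]octan-3-yl]acetaldehyde F6, and Ph3P=CH2 (THF, −78 → 0 °C) turns it into 14. The unhindered aldehydes should react with the ylides well before the crowded C8 and C9 ketones.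

**Further compounds**

F1 | step 5 | 3-methylbut-2-en-1-yl (6R)-6-methyl-4-[(3-methylbut-2-en-1-yl)oxy]-3,5-dioxooctanoate (C4 configurationally labile) | CC[C@@H](C)C(=O)C(OCC=C(C)C)C(=O)CC(=O)OCC=C(C)C
F2 | step 5 | 3-methylbut-2-en-1-yl (6R)-4-hydroxy-6-methyl-4-(2-methylbut-3-en-2-yl)-3,5-dioxooctanoate (both C4 epimers) | CC[C@@H](C)C(=O)C(O)(C(C)(C)C=C)C(=O)CC(=O)OCC=C(C)C
F3 | step 5 | (5S)-5-[(2R)-2-methylbutanoyl]-5-(2-methylbut-3-en-2-yl)furan-2,4(3H,5H)-dione (C1 epimer of 10) | CC[C@@H](C)C(=O)[C@@]1(C(C)(C)C=C)OC(=O)CC1=O
F0 | step 8 | none | none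
F4 | step 9 | (1S,3S,5S)-4,4-dimethyl-5-[(2R)-2-methylbutanoyl]-7,8-dioxo-1-(prop-2-en-1-yl)-6-oxabicyclo[3.2.1]octane-3-carbaldehyde (formyl anti to the lactone bridge, after equilibration) | CC[C@@H](C)C(=O)[C@@]12OC(=O)[C@@](CC=C)(C[C@H](C=O)C1(C)C)C2=O
F5 | step 9 | (1S,3R,5S)-3-(2-methoxyethenyl)-4,4-dimethyl-5-[(2R)-2-methylbutanoyl]-1-(prop-2-en-1-yl)-6-oxabicyclo[3.2.1]octane-7,8-dione (E/Z mixture) | CC[C@@H](C)C(=O)[C@@]12OC(=O)[C@@](CC=C)(C[C@H](C=COC)C1(C)C)C2=O
F6 | step 9 | 2-[(1S,3R,5S)-4,4-dimethyl-5-[(2R)-2-methylbutanoyl]-7,8-dioxo-1-(prop-2-en-1-yl)-6-oxabicyclo[3.2.1]octan-3-yl]acetaldehyde | CC[C@@H](C)C(=O)[C@@]12OC(=O)[C@@](CC=C)(C[C@H](CC=O)C1(C)C)C2=O
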